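## The problem

Compound 12 is a diaryl ether in which two tetrasubstituted benzene rings share one oxygen and no stereocentre is present, so the task is purely regiochemical. Ring A carries the ether oxygen at C1, a methoxy group at C2 and bromine at C3 and C5, whereas ring B carries the ether oxygen at C1, a free hydroxyl at C2, bromine at C3 and C5 and a methoxy group at C6. Three oxygen functions must be told apart: the C2 oxygen of ring A ends as a methyl ether, and of the two oxygens flanking the ether carbon of ring B one is methylated and one stays free. The ether bond joins ring A to a ring B carbon that is hindered on both sides, so ring B can only serve as the nucleophilic partner in ether formation. Once in place, the four aryl bromides exclude hydrogenolysis, dissolving metals, aryllithium chemistry and low-valent palladium or nickel, and the two methyl ethers must survive whatever frees the phenol. The enabling feature is that on each ring both bromines lie ortho (C3) and para (C5) to the oxygen at C2, and on ring B the same two carbons are also para and ortho to the oxygen at C6. These are the positions an electrophile attacks in the halogen-free diaryl ether, so all four C–Br bonds can be made late in one operation.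

## Retrosynthesis

**12 ⇒ 11.** The O–H bond of the ring B hydroxyl is traced back to an O–CH2Ph bond. A benzyl group tolerates carbonate bases, peracid and ionic bromination, and it can be removed by a boron Lewis acid without hydrogen, which the four aryl bromides require. Compound 11 has no free hydroxyl and is therefore easier to handle than 12. The forward step must break only the O–CH2Ph bond of 11 and leave two aryl methyl ethers untouched.

**11 ⇒ 10.** The O–CH3 bond of ring A is cut. Methylation has to follow the bromination, because ring A must be halogenated as a free phenol. Since ring B is benzylated, 10 has a single hydroxyl and the forward methylation needs no selectivity.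

**10 ⇒ 9.** All four C–Br bonds are cut at once. Bringing the bromines in on separate building blocks would weaken the phenoxide needed for ether formation, slow both aryl migrations and require a separately prepared brominated ring A unit. Late bromination instead leads back to 9, which has only hydrogen at the four sites and is four heavy atoms simpler. The forward reaction must be site-selective on both rings, stop at four substitutions and spare the benzyl ether.

**9 ⇒ 7 (through formate 8).** The C–O bond of the ring A phenol is traced to a C–CHO bond. The same formyl group activates ring A for ether formation in the step before, so 7 needs no separate activating group. Peracid oxidation with aryl migration must then turn the formyl group into the hydroxyl that directs the bromination.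

**7 ⇒ 5 + 6.** The diaryl ether C–O bond is cut on the ring A side. The ring B carbon lies between two oxygen substituents and cannot be activated for substitution, whereas the fluorine of 6 is ortho to a formyl group. The cut divides the skeleton into two monocyclic pieces, and the forward step is an addition–elimination by the hindered phenoxide of 5.

**5 ⇒ 3 (through formate 4) ⇒ 1 + 2.** The central C–O bond of ring B is again derived from a C–CHO bond, and the O–CH2Ph bond is cut. Salicylaldehyde 1 already has the two flanking oxygens differentiated (one methoxy, one free hydroxyl), and its aldehyde carbon marks the future ether position. Benzylation with 2 and aryl migration should give 5 with no regiochemical question.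

## Roads not taken

Alternative 1: The cut runs through ring B, which would be built from an acyclic chain. O-Alkylation of 3,5-dibromo-2-methoxyphenol A1 would give methyl 6-(3,5-dibromo-2-methoxyphenoxy)-5-oxohexanoate A2. KOtBu would cyclise A2 by intramolecular Claisen condensation to 2-(3,5-dibromo-2-methoxyphenoxy)cyclohexane-1,3-dione A3. O-Methylation of A3 would give the vinylogous ester 2-(3,5-dibromo-2-methoxyphenoxy)-3-methoxycyclohex-2-en-1-one A4. Dehydrogenation of A4 to 2-(3,5-dibromo-2-methoxyphenoxy)-3-methoxyphenol A5 and dibromination of A5 would reach 12.
- Merits: no protecting group is needed, the OH/OMe difference on ring B arises naturally because the dione A3 is methylated once, and the ring A bromines are fixed from the start in A1. In these respects it is better than the chosen plan.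
- Weak points: a benzene ring whose oxygenation pattern can be bought is made de novo; the aromatisation of A4 must be done beside two aryl bromides, which excludes palladium dehydrogenation; the sequence runs to about nine steps.
- Comparison: the chosen plan sets against the cleaner ring A regiochemistry its seven steps of standard aromatic chemistry and the firm precedent for phenol-directed bromination.

Alternative 2: The cut runs through ring A, which would be assembled by a formal [3+3] cyclocondensation. The bis-silyl dienol ether 1-(benzyloxy)-3-methoxy-2-{[4-methoxy-2,4-bis(trimethylsilyloxy)buta-1,3-dien-1-yl]oxy}benzene A6 and 2-bromo-3-(trimethylsilyloxy)prop-2-enal A7 would be joined under TiCl4. The product would be methyl 3-[2-(benzyloxy)-6-methoxyphenoxy]-5-bromo-2-hydroxybenzoate A8.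
- Merits: the C5 bromine and the hydroxyl of ring A are placed by ring construction, so the ring A pattern of A8 is not open to doubt.
- Weak points: A6 has to be made from hindered phenol 5 by chain attachment and double silylation; the strong Lewis acid needed to activate A7 meets a benzyl ether; the ester of A8 sits where bromine must end up, so saponification and bromodecarboxylation follow; ring B still needs two late electrophilic brominations.
- Comparison: this road replaces only one of the four C–Br bond formations and costs several extra steps. It is better only in the certainty of the ring A pattern, and the chosen plan reaches the same pattern in one step through the free phenol.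

Alternative 3: The cut removes both flanking C–O bonds of ring B, which would come from formyl groups. Substitution of the doubly activated 2-fluoroisophthalaldehyde A9 by A1 would give 2-(3,5-dibromo-2-methoxyphenoxy)isophthalaldehyde A10. A double peracid oxidation of A10 with aryl migration would give 2-(3,5-dibromo-2-methoxyphenoxy)benzene-1,3-diol A11. Monomethylation of A11 to A5 and dibromination would finish the synthesis.
- Merits: the route is about as short as the chosen one, needs no protecting group, the ether formation is easier, and the ring A halogens are unambiguous. In these respects it is as good or better.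
- Weak points: the two hydroxyls of A11 are equivalent, so monomethylation is statistical; the first aryl migration in A10 must occur on a ring still carrying a second electron-withdrawing formyl group, where hydride migration to the acid competes; A9 is a costly starting material.
- Comparison: the chosen plan differentiates the ring B oxygens from the first step through 1, runs each aryl migration on an electron-rich monoaldehyde and installs all four halogens in one operation. It pays for this with one protecting group and with reliance on directing effects in both rings.

Key step: step 5

Remark on the chemistry: ring locants are those defined in "The problem"; the target has no stereocentres, so no configuration has to be assigned.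

Step 1
Reactants: 1 2-hydroxy-6-methoxybenzaldehyde; 2 benzyl bromide
Product: 3 2-(benzyloxy)-6-methoxybenzaldehyde
Conditions: K2CO3, DMF, rt to 60 °C
Reagents that add atoms: none
Why: Williamson ether synthesis; the phenoxide formed with K2CO3 in DMF displaces bromide from the unhindered benzylic carbon by an SN2 reaction, and the aldehyde is inert to these conditions.

Step 2
Reactants: 3 2-(benzyloxy)-6-methoxybenzaldehyde
Product: 5 2-(benzyloxy)-6-methoxyphenol, via 2-(benzyloxy)-6-methoxyphenyl formate 4 (not isolated)
Conditions: mCPBA, CH2Cl2, 0 °C to rt; then K2CO3, MeOH, rt
Reagents that add atoms: 3-chloroperoxybenzoic acid (mCPBA), O=C(OO)c1cccc(Cl)c1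
Why: Dakin-type Baeyer–Villiger oxidation; the aryl group with two ortho alkoxy donors should migrate in the Criegee intermediate in preference to hydride, and the resulting formate 4 is cleaved by base-catalysed methanolysis.

Step 3
Reactants: 5 2-(benzyloxy)-6-methoxyphenol; 6 2-fluorobenzaldehyde
Product: 7 2-[2-(benzyloxy)-6-methoxyphenoxy]benzaldehyde
Conditions: K2CO3, DMAc, 120 °C
Reagents that add atoms: none
Why: Nucleophilic aromatic substitution by addition–elimination; the ortho formyl group stabilises the Meisenheimer intermediate and fluoride is the best leaving group for this mechanism, while heat in a dipolar aprotic solvent compensates for the hindered phenoxide.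

Step 4
Reactants: 7 2-[2-(benzyloxy)-6-methoxyphenoxy]benzaldehyde
Product: 9 2-[2-(benzyloxy)-6-methoxyphenoxy]phenol, via 2-[2-(benzyloxy)-6-methoxyphenoxy]phenyl formate 8 (not isolated)
Conditions: mCPBA, CH2Cl2, rt; then K2CO3, MeOH, rt
Reagents that add atoms: 3-chloroperoxybenzoic acid (mCPBA), O=C(OO)c1cccc(Cl)c1
Why: Second Dakin-type Baeyer–Villiger oxidation; the ortho aryloxy oxygen should make ring A migrate in preference to hydride, methanolysis of formate 8 frees the ring A phenol, and the benzyl and methyl ethers are stable to peracid and carbonate.

Step 5
Reactants: 9 2-[2-(benzyloxy)-6-methoxyphenoxy]phenol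
Product: 10 2-[2-(benzyloxy)-3,5-dibromo-6-methoxyphenoxy]-4,6-dibromophenol
Conditions: Br2 (4.1 equiv), NaOAc, AcOH–CH2Cl2, 0 °C to rt, dark; aq. Na2S2O3
Reagents that add atoms: bromine, BrBr
Why: Four successive electrophilic aromatic substitutions proceed through arenium ions, as in the known polybromination of phenols and alkoxyarenes with bromine in buffered acetic acid, and no ring is closed and no stereocentre is formed. On ring A the free hydroxyl at C2 is the strongest donor and sends bromine to its ortho carbon C3 and its para carbon C5, whereas an ether at C2 would let the second bromine enter para to the aryloxy oxygen. On ring B the benzyloxy and methoxy groups are meta to each other, so C3 and C5 are each ortho to one and para to the other, as in a resorcinol diether, while C4 is activated only by the twisted and weakly donating central aryloxy oxygen. The step needs site selectivity on both rings, a stop at four substitutions and survival of the benzyl ether. The first is secured by these matched directing effects, and the second by the stoichiometry and by the fact that every remaining ring position is meta to the strong donors and flanked by bromine. NaOAc converts the HBr formed into NaBr so that the benzyl ether is not cleaved by acid, and ionic conditions in the dark leave the unactivated benzyl ring and the benzylic CH2 untouched. The partly brominated species formed on the way are expected to converge on 10 whatever the order of attack.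

Step 6
Reactants: 10 2-[2-(benzyloxy)-3,5-dibromo-6-methoxyphenoxy]-4,6-dibromophenol
Product: 11 1-(benzyloxy)-4,6-dibromo-2-(3,5-dibromo-2-methoxyphenoxy)-3-methoxybenzene
Conditions: MeI, K2CO3, DMF, rt
Reagents that add atoms: iodomethane, CI
Why: Williamson methylation of the only free phenol; the dibrominated phenol is acidic enough for K2CO3, and methyl iodide is small enough for the doubly ortho-substituted phenoxide.

Step 7
Reactants: 11 1-(benzyloxy)-4,6-dibromo-2-(3,5-dibromo-2-methoxyphenoxy)-3-methoxybenzene
Product: 12 4,6-dibromo-2-(3,5-dibromo-2-methoxyphenoxy)-3-methoxyphenol
Conditions: BCl3, pentamethylbenzene, CH2Cl2, −78 °C; aq. work-up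
Reagents that add atoms: none
Why: Lewis-acid debenzylation; BCl3 coordinates the benzyl ether oxygen and the benzyl group leaves as a cation that pentamethylbenzene traps by Friedel–Crafts alkylation, while at −78 °C aryl methyl ethers and aryl bromides should remain intact, which hydrogenolysis could not guarantee.

## Compound list

1 | 2-hydroxy-6-methoxybenzaldehyde | COc1cccc(O)c1C=O | starting material
2 | benzyl bromide | BrCc1ccccc1 | starting material
3 | 2-(benzyloxy)-6-methoxybenzaldehyde | COc1cccc(OCc2ccccc2)c1C=O | intermediate
4 | 2-(benzyloxy)-6-methoxyphenyl formate | COc1cccc(OCc2ccccc2)c1OC=O | intermediate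
5 | 2-(benzyloxy)-6-methoxyphenol | COc1cccc(OCc2ccccc2)c1O | intermediate
6 | 2-fluorobenzaldehyde | O=Cc1ccccc1F | starting material
7 | 2-[2-(benzyloxy)-6-methoxyphenoxy]benzaldehyde | O=Cc1ccccc1Oc1c(OC)cccc1OCc1ccccc1 | intermediate
8 | 2-[2-(benzyloxy)-6-methoxyphenoxy]phenyl formate | O=COc1ccccc1Oc1c(OC)cccc1OCc1ccccc1 | intermediate
9 | 2-[2-(benzyloxy)-6-methoxyphenoxy]phenol | Oc1ccccc1Oc1c(OC)cccc1OCc1ccccc1 | intermediate
10 | 2-[2-(benzyloxy)-3,5-dibromo-6-methoxyphenoxy]-4,6-dibromophenol | Oc1c(Br)cc(Br)cc1Oc1c(OC)c(Br)cc(Br)c1OCc1ccccc1 | intermediate
11 | 1-(benzyloxy)-4,6-dibromo-2-(3,5-dibromo-2-methoxyphenoxy)-3-methoxybenzene | COc1c(Br)cc(Br)cc1Oc1c(OC)c(Br)cc(Br)c1OCc1ccccc1 | intermediate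
12 | 4,6-dibromo-2-(3,5-dibromo-2-methoxyphenoxy)-3-methoxyphenol | COc1c(Br)cc(Br)cc1Oc1c(O)c(Br)cc(Br)c1OC | target

Total step count: 7. Longest linear sequence: 7 steps (1 to 12).

## Least certain steps

**Step 5 (key step).** The most likely failures are these:
- loss of site selectivity in the second substitution of ring A (attack para to the aryloxy oxygen);
- under- or over-bromination, because two rings of different reactivity share one charge of bromine;
- acid cleavage of the benzyl ether if buffering is insufficient.

The fallback splits the halogenation over two stages, using the formyl group as a temporary deactivator of ring A. It sets out from 7. NBS (2 equiv) in MeCN should brominate only ring B to give 2-[2-(benzyloxy)-3,5-dibromo-6-methoxyphenoxy]benzaldehyde F1. Peracid oxidation would give 2-[2-(benzyloxy)-3,5-dibromo-6-methoxyphenoxy]phenyl formate F2, and methanolysis would give 2-[2-(benzyloxy)-3,5-dibromo-6-methoxyphenoxy]phenol F3. Bromine (2 equiv) with NaOAc in acetic acid then acts on the ring A phenol alone, since ring B is already deactivated, and the fallback comes back to the route at 10.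

**Step 4.** Hydride migration in place of aryl migration would lead to the carboxylic acid, because an aryloxy group is a weaker donor than an alkoxy group, and the peracid could oxidise the electron-rich ring B. The fallback avoids the oxidation by bringing ring A in with its oxygen already in place. It sets out from 5. A copper-catalysed Ullmann ether coupling (CuI, picolinic acid, K3PO4, DMSO, 90 °C) with commercial 1-bromo-2-(methoxymethoxy)benzene would give 1-(benzyloxy)-3-methoxy-2-[2-(methoxymethoxy)phenoxy]benzene F4. HCl in methanol removes the acetal, and the fallback comes back at 9.

**Step 3.** Slow substitution by the doubly ortho-substituted phenoxide would allow base-induced decay of the aldehyde at the temperature required. The fallback uses a far stronger acceptor and sets out from 5. 1-Fluoro-2-nitrobenzene with K2CO3 in DMF at 60 °C would give 1-(benzyloxy)-3-methoxy-2-(2-nitrophenoxy)benzene F5. Reduction with Fe and NH4Cl in aqueous ethanol would give 2-[2-(benzyloxy)-6-methoxyphenoxy]aniline F6. Diazotisation (NaNO2, H2SO4, 0 °C) would give 2-[2-(benzyloxy)-6-methoxyphenoxy]benzenediazonium hydrogensulfate F7. Hydroxy-dediazoniation with Cu2O and Cu(NO3)2 in water brings the fallback back at 9. Both ortho positions of ring B are blocked, so radical ring closure to a dibenzofuran is not available.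

**Step 7.** The Lewis acid could also demethylate one of the ethers next to the diaryl ether oxygen, by chelation, if the temperature rises, and debenzylation of the hindered, electron-poor ether could be incomplete. The fallback removes the benzyl group oxidatively and sets out from 11. NBS under visible light in PhCF3 should brominate the benzylic position, the only readily abstracted hydrogen, to give racemic 1-[bromo(phenyl)methoxy]-4,6-dibromo-2-(3,5-dibromo-2-methoxyphenoxy)-3-methoxybenzene F8. Aqueous NaHCO3 hydrolyses this α-bromo ether, and the fallback comes back at 12.

## Further compounds

F1 | step 5 | 2-[2-(benzyloxy)-3,5-dibromo-6-methoxyphenoxy]benzaldehyde | O=Cc1ccccc1Oc1c(OC)c(Br)cc(Br)c1OCc1ccccc1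
F2 | step 5 | 2-[2-(benzyloxy)-3,5-dibromo-6-methoxyphenoxy]phenyl formate | O=COc1ccccc1Oc1c(OC)c(Br)cc(Br)c1OCc1ccccc1
F3 | step 5 | 2-[2-(benzyloxy)-3,5-dibromo-6-methoxyphenoxy]phenol | Oc1ccccc1Oc1c(OC)c(Br)cc(Br)c1OCc1ccccc1
F4 | step 4 | 1-(benzyloxy)-3-methoxy-2-[2-(methoxymethoxy)phenoxy]benzene | COCOc1ccccc1Oc1c(OC)cccc1OCc1ccccc1
F5 | step 3 | 1-(benzyloxy)-3-methoxy-2-(2-nitrophenoxy)benzene | O=[N+]([O-])c1ccccc1Oc1c(OC)cccc1OCc1ccccc1
F6 | step 3 | 2-[2-(benzyloxy)-6-methoxyphenoxy]aniline | Nc1ccccc1Oc1c(OC)cccc1OCc1ccccc1
F7 | step 3 | 2-[2-(benzyloxy)-6-methoxyphenoxy]benzenediazonium hydrogensulfate | N#[N+]c1ccccc1Oc1c(OC)cccc1OCc1ccccc1.OS(=O)(=O)[O-]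
F8 | step 7 | 1-[bromo(phenyl)methoxy]-4,6-dibromo-2-(3,5-dibromo-2-methoxyphenoxy)-3-methoxybenzene (racemic) | COc1c(Br)cc(Br)cc1Oc1c(OC)c(Br)cc(Br)c1OC(Br)c1ccccc1
A1 | alternative 1 | 3,5-dibromo-2-methoxyphenol | COc1c(Br)cc(Br)cc1O
A2 | alternative 1 | methyl 6-(3,5-dibromo-2-methoxyphenoxy)-5-oxohexanoate | COC(=O)CCCC(=O)COc1cc(Br)cc(Br)c1OC
A3 | alternative 1 | 2-(3,5-dibromo-2-methoxyphenoxy)cyclohexane-1,3-dione | COc1c(Br)cc(Br)cc1OC1C(=O)CCCC1=O
A4 | alternative 1 | 2-(3,5-dibromo-2-methoxyphenoxy)-3-methoxycyclohex-2-en-1-one | COC1=C(Oc2cc(Br)cc(Br)c2OC)C(=O)CCC1
A5 | alternative 1 | 2-(3,5-dibromo-2-methoxyphenoxy)-3-methoxyphenol | COc1c(Br)cc(Br)cc1Oc1c(O)cccc1OC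
A6 | alternative 2 | 1-(benzyloxy)-3-methoxy-2-{[4-methoxy-2,4-bis(trimethylsilyloxy)buta-1,3-dien-1-yl]oxy}benzene (double-bond geometry not defined) | COC(O[Si](C)(C)C)=CC(O[Si](C)(C)C)=COc1c(OC)cccc1OCc1ccccc1
A7 | alternative 2 | 2-bromo-3-(trimethylsilyloxy)prop-2-enal (double-bond geometry not defined) | O=CC(Br)=CO[Si](C)(C)C
A8 | alternative 2 | methyl 3-[2-(benzyloxy)-6-methoxyphenoxy]-5-bromo-2-hydroxybenzoate | COC(=O)c1cc(Br)cc(Oc2c(OC)cccc2OCc2ccccc2)c1O
A9 | alternative 3 | 2-fluoroisophthalaldehyde | O=Cc1cccc(C=O)c1F
A10 | alternative 3 | 2-(3,5-dibromo-2-methoxyphenoxy)isophthalaldehyde | COc1c(Br)cc(Br)cc1Oc1c(C=O)cccc1C=O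
A11 | alternative 3 | 2-(3,5-dibromo-2-methoxyphenoxy)benzene-1,3-diol | COc1c(Br)cc(Br)cc1Oc1c(O)cccc1O
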